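All runs come from a simulation with constants of no real substance.

- Dusk cannot turn all its substrate into target: each target takes one coupling partner to form the intermediate and, if the released group is caught as idle adduct, a second, yet dusk charges 1.00 equiv.

common to all: substrate 0.10 M

| charge | coupling partner | protic impurity | remark | time |
|---|---|---|---|---|
| Thursday's | 0.76 equiv | 2 mM | run made earlier |  |
| Wednesday's | 1.6 equiv | 2 mM | run made earlier |  |
| dusk | 1.00 equiv | 2.00 mM |  | 2.5 h |
| summer | 1.50 equiv | 2.00 mM |  | 2.5 h |
| winter | 2.20 equiv | 2.00 mM |  | 2.5 h |

| run | time / min | substrate / % | target / % |
|---|---|---|---|
| Thursday's | 6.00 | 80.0 | 1.0 |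
| Thursday's | 15.0 | 69.7 | 3.9 |
| Thursday's | 30.0 | 65.6 | 9.7 |
| Thursday's | 80.0 | 64.1 | 22.9 |
| Wednesday's | 6.00 | 61.8 | 2.3 |
| Wednesday's | 15.0 | 46.2 | 7.5 |
| Wednesday's | 30.0 | 40.4 | 16.8 |
| Wednesday's | 80.0 | 35.4 | 40.3 |

(standard deviation of a reading: 0.3 percentage points)

- part of the substrate that has reacted at the end, dusk
- part of the substrate that has reacted at the end, summer
- part of the substrate that has reacted at the end, winter
- what raising the equivalents of coupling partner from its lowest to its highest value here does to the part of the substrate that has reacted (changes below 5 percentage points count as none) (it rises / it falls / no change)

- released group is meant together with its idle adduct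
- steps under discussion: substrate + coupling partner <-> intermediate; intermediate <-> target + released group; coupling partner + released group <-> idle adduct; coupling partner + protic impurity -> quenched reagent; target + released group -> side product

- Thursday's run shows that catch: from 30.0 min to 80.0 min target gains 13 percentage points, but substrate loses 1.5 points.
- I take the impurity's share from the partner and count two per target, which gives 49.0% at dusk. This is my partner budget: the fraction of the substrate that can stand as target with every released group bound.
- The budget is below the whole charge, so I treat partner as dusk's limiting reagent.
- Counted exactly, as fractions of the charge, reacted substrate is the budget plus half of a sum: intermediate minus free partner plus unbound released group plus side product. The readings show neither of the last two, so I assume both are small and drop them.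
- Thursday's last reading gives intermediate 13.0% and free partner 15.2%. I assume their ratio scales with substrate, and dusk should end with less substrate, so its reacted part stays under 49.0%: my upper bound.
- Dusk charges more partner but runs nearly twice as long, so the runs give no firm figure; as an assumption, I allow it at most Thursday's 15.2% free partner. With the ratio scaled to 0.680, my lower bound is 46.6%.
- The budgets of summer, 74.0%, and winter, 109%, climb, so I expect reacted substrate to rise with partner.
- The forecast gives 52%, 69% and 84%, with the trend it rises, on the ground that “Each target therefore costs nearly two equivalents of partner”, and its dusk value stands above my bracket.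
- The flask gives 48.0%, 66.8% and 83.0%, a change of 35 points: it rises.

    substrate + coupling partner ⇌ intermediate (K = 14.0 M⁻¹, k = 0.0120 M⁻¹ s⁻¹)
    intermediate ⇌ target + released group (K = 0.240 M, k = 2.40 × 10⁻⁴ s⁻¹)
    coupling partner + released group ⇌ idle adduct, settled at all times (K = 3100 M⁻¹)
    coupling partner + protic impurity → quenched reagent (k = 0.780 M⁻¹ s⁻¹)
    target + released group → side product (k = 0.00140 M⁻¹ s⁻¹)

- Dusk lands 1 point under its budget, with intermediate at 7.44% of the substrate and free partner at 10.8% of its own charge. A neighbour of winter, cut to 0.880 equiv of partner, has a budget of 43.0%. That neighbour reacts 42.7%, with target at 36.1% and substrate left at 57.3%.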